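The numbers in the tables were generated by integration from invented constants.

I start from the spare Rea.

| flask | Sbt | Rea | remark | time |
|---|---|---|---|---|
| noon | 20 mM | 26 mM | run made earlier |  |
| summer | 10 mM | 26 mM | run made earlier |  |
| spring | 15 mM | 26 mM | run made earlier |  |
| ochre | 20 mM | 26.0 mM (fed, over 40 h) | all else is in the flask from the start; the feed brings no volume worth counting | 2.0 d |
| amber | 20 mM | 26.0 mM | everything together at the start | 2.0 d |
| grey | 20 mM (fed, over 40 h) | 26.0 mM | all else is in the flask from the start; the feed brings no volume worth counting | 2.0 d |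

| run | time / h | Pdt / % |
|---|---|---|
| noon | 4.00 | 50.0 |
| noon | 8.00 | 51.0 |
| noon | 15.0 | 46.6 |
| noon | 25.0 | 43.6 |
| noon | 50.0 | 40.1 |
| summer | 8.00 | 40.4 |
| summer | 15.0 | 26.5 |
| summer | 25.0 | 15.3 |
| summer | 30.0 | 12.3 |
| summer | 40.0 | 7.9 |
| spring | 3.00 | 49.8 |
| spring | 10.0 | 42.8 |
| spring | 20.0 | 32.3 |
| spring | 30.0 | 25.8 |
| spring | 40.0 | 20.3 |

(each reading ± 0.5 percentage points)

- a reading or a percentage of Pdt counts all its forms, free or not

- the best flask by amount of Pdt, in percent of the Sbt charged; "all alike" if 1.5 percentage points covers them all (ochre / amber / grey / all alike)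
- amount of Pdt at the end, in percent of the Sbt charged, ochre
- amount of Pdt at the end, in percent of the Sbt charged, amber
- amount of Pdt at the end, in percent of the Sbt charged, grey

Ochre, amber and grey carry the same charges, so by charge Sbt is the limiting reagent, and Rea stands over by

spare Rea = 26.0 mM − 20 mM = 6.00 mM

Amber repeats noon, so I draw noon's curve. It climbs on average at 2.50 mM h⁻¹ over the first 4.00 h, bends at 51.0% near 8.00 h, then sags to 40.1% at 50.0 h. Pdt stands lower where more Rea stands over: at 25.0 h summer, with 16.0 mM spare, holds 15.3% against noon's 43.6%.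

So I take the forming of Pdt as over early, and assume that each Sbt takes one Rea and each Pdt lost takes one more. Taking summer's fall as a steady fraction per hour and running its first two readings back to time zero gives, as a reading, the share of Sbt that becomes Pdt:

share = 40.4% × (40.4% ÷ 26.5%) to the power 8.00 h ÷ (15.0 h − 8.00 h) = 65.4%

floor = 65.4% − 6.00 mM ÷ 20 mM = 35.4%

This floor, the Pdt that stands once the spare Rea has gone onto it, is the level I expect the curve to run into. Noon's last reading is still 4.7 percentage points above it, so I put amber near 40.1%. Where some Sbt stays unreacted, its Rea is free to go onto Pdt, so the same balance then takes the reacted part in place of the whole charge.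

The forecast names ochre best, with 45.5% for ochre, 40% for amber and 29% for grey: “Ochre keeps Rea scarce while Sbt remains, so Pdt is little attacked.”

The flasks give 46.5% for ochre, 39.2% for amber and 30.2% for grey, so ochre is best.

    Sbt + Rea → Pdt (k = 0.00800 L mol⁻¹ s⁻¹)
    Sbt + Rea → Ofp (k = 0.00400 L mol⁻¹ s⁻¹)
    Tsp ⇌ Pdt, rate k3*(cs3 - [Pdt]) while solid is left; crystals form when [Pdt] > cs3 (solubility = 11.0 mM, k = 0.00350 s⁻¹)
    Rea + Pdt → Ofp2 (k = 0.00130 L mol⁻¹ s⁻¹)

Ochre has not come to rest at 2.0 d: 9.6% of its Rea still stands, which is 2.50 mM. At 20.0 d its Rea is 0% and its Pdt 36.4%, against the floor of 35.4%, and amber's Pdt stands at 36.4% by then too, so ochre's lead of 7.3 points at 2.0 d has closed. Grey's Pdt goes from 30.2% to 30.4%. At 20.0 d, with Rea 0% and 3.76% of its Sbt unreacted, grey has a floor of 29.2% and holds 30.4%.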